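Molar-minutes were the unit of the meeting: the analyst laid the runs out by exposure, c_reagent·t, the charged concentration of reagent times the time, and asked that target be watched against it.

| flask | substrate | reagent | remark | time |
|---|---|---|---|---|
| ash | 0.80 M | 0.17 M | run made earlier |  |
| elm | 0.80 M | 0.77 M | run made earlier |  |
| oak | 1.9 M | 0.88 M | run made earlier |  |
| Saturday's | 0.80 M | 0.880 M |  | 50 min |
| Friday's | 2.5 M | 0.200 M |  | 15 min |

- ash (time / min: target / %, substrate / %): 12.0: 1.9, 53.6; 25.0: 0.5, 49.3; 40.0: 6.3, 47.9; 50.0: 7.7, 46.0
- elm (time / min: target / %, substrate / %): 12.0: 8.7, 40.1; 25.0: 12.6, 29.4; 40.0: 15.9, 24.2; 50.0: 18.1, 21.4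
- oak (time / min: target / %, substrate / %): 4.00: 3.7, 49.6; 10.0: 7.6, 42.2; 20.0: 10.8, 36.6; 50.0: 14.3, 30.4

(readings scatter by 1 percentage point)

- a reading or a percentage of target counts all its forms, free or not
- a reading of substrate is of its free form alone

- the flask that ends with the higher amount of target, in percent of the substrate charged, or "neither" when 2 percentage points or less lies between them (Saturday's / Friday's / neither)
- final target, as a percentage of the substrate charged, in Saturday's
- final target, as a percentage of the substrate charged, in Friday's

The analyst reported that ash at 50.0 min, elm at 12.0 min and oak at 10.0 min, despite their different times, stand at similar exposures of 8.50 M·min, 9.24 M·min and 8.80 M·min, and read 7.7%, 8.7% and 7.6% of target. I took the minutes and, in a reckoning of my own, replaced that stretch of curve by its mean slope φ, the target fraction gained per molar-minute, 0.00904 M⁻¹ min⁻¹.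

The analyst tested the error of that mean. At oak's 4.00 min, φ gives 3.18% against a reading of 3.7%, inside the scatter, but at elm's 50.0 min it gives 34.8% against 18.1%, so elm's readings have bent away from the line by then. Friday's exposure of 3.00 M·min is a little less than that of oak's first reading, 3.52 M·min, so I extended the line to it, and φ gives Friday's 2.71%. Saturday's 44.0 M·min lies beyond the straight stretch, so I scaled elm's end reading instead and got 20.7%.

The forecast's author, arguing from “a fast first-order reversible change to a hidden form”, named Saturday's, with 20% (17% to 23%) for Saturday's and 2.2% (1.3% to 3.5%) for Friday's, a lower Friday's figure than mine.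

    substrate ⇌ intermediate A (K = 0.721, k = 1.21 min⁻¹)
    substrate + reagent → intermediate B (k = 0.0759 M⁻¹ min⁻¹)
    reagent + intermediate A ⇌ intermediate C (K = 18.0 M⁻¹, k = 0.00907 M⁻¹ min⁻¹)
    intermediate B ⇌ target (K = 0.400, k = 0.156 min⁻¹)
    substrate + target ⇌ idle adduct, settled at all times (K = 0.947 M⁻¹)

Saturday's ended at 19.5% and Friday's at 2.59%, so Saturday's holds more target, as the forecast said, and φ landed 0.12 percentage points from Friday's result. Part of the gap between the two flasks lies in Friday's reagent concentration: charged at Saturday's level, its substrate and time held, Friday's flask ends at 9.92% rather than 2.59%. A neighbour of Friday's charged with 0.80 M of reagent has an exposure of 12.0 M·min, where φ gives 10.9%, and that neighbour ends at 9.17%.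

(The readings stem from a simulated flask with made-up constants; the scatter is artificial.)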